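## Analysis of the target

The target is a 5,6,7,8-tetrahydroquinoline: a pyridine (ring A: N1, C2, C3, C4, C4a, C8a) fused to a six-membered carbocycle (ring B: C4a, C5, C6, C7, C8, C8a). C6 is the only stereocentre, an all-carbon quaternary centre bearing the 3,4-dimethoxyphenyl group, the ring methylenes C5 and C7, and the chain CH2CH2N(CH3)C(O)CH3. By the CIP rules (aryl > CH2CH2N > C5 > C7) the SMILES encodes R. No second stereocentre, heteroatom or carbonyl lies within two bonds of C6, and all three alkyl arms on it are methylene groups, so the centre has to be set by reagent control. The feature the route uses is this: two of these arms are two-carbon chains ending at nitrogen, C7–C8–C8a(=N1) in ring B and CH2–CH2–N in the side chain. Both can come from the same 2-cyanoethyl group, the first by using C≡N as C8a and N1 of ring A, the second by a one-carbon degradation; C6 is stereogenic only because the two arms end differently. Sensitive groups are the electron-rich dimethoxyphenyl ring (electrophiles, oxidants, strong acid) and the basic pyridine nitrogen (metal coordination, N-oxidation, quaternisation). The difficulties are the enantioselective construction of a remote quaternary benzylic centre and the regiochemistry of the ring fusion (N1 on the longer arm of C6).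

## Retrosynthetic reasoning

**17 to 16.** The acetyl C–N bond is cut last. This leaves secondary amine 16, and the forward step is a plain N-acylation with no selectivity issue.

**16 to 12 (through 15, 14, 13).** The N-methyl carbon is traced back to the carbonyl carbon of carbamate 15, so a hydride reduction delivers it. The N–CH2 bond of the chain is traced back to a C–CH2 bond: isocyanate 14 arises from primary amide 13 by a 1,2-shift of the chain CH2 from carbon to nitrogen, and 13 comes from nitrile 12 by hydration. This costs one carbon but makes the side chain a 2-cyanoethyl group, the same group that ring B needs. The migrating carbon is a primary CH2 two bonds from C6, so the stereocentre is not touched.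

**12 to 9 and 10 (key disconnection, through 11).** Three bonds of ring A are cut: C8a–C4a, C4–C3 and N1–C2. Because C8a–C4a is the fusion bond, ring B opens as well. N1≡C8a becomes a nitrile, C4a≡C4 a terminal alkyne, and C2/C3 come from silylalkyne 10; the silyl group at C2 in 11 is a traceless handle that keeps the external alkyne from coupling with itself. The precursor 9 is acyclic and has a mirror plane, with two enantiotopic 2-cyanoethyl arms on the future C6. This is the only cut of ring A that makes the arm C7–C8–C8a identical to the precursor of the side chain. The forward reaction must therefore close both rings and, by engaging one of the two nitriles, create the stereocentre, all in one operation.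

**9 to 4 (through 7 and 6).** The propargyl arm is taken apart by two one-carbon disconnections: the terminal alkyne carbon comes from diazophosphonate 8 acting on aldehyde 7, and the CH2 comes from the ylide of phosphonium salt 5 acting on aldehyde 4 via enol ether 6. A propargyl group cannot be placed on this carbon directly, because once the two cyanoethyl arms are in place no acidifying group remains. The formyl group of 4 serves both as the activating group for building the quaternary carbon and as the seed of the propargyl arm.

**4 to 1 and 2 (through 3).** Both bonds from the quaternary carbon to the cyanoethyl arms are cut. The forward reaction is a double conjugate addition of aldehyde 1 to acrylonitrile 2 through mono-adduct 3. The product is symmetrical, so there is no selectivity problem, and the quaternary carbon is assembled in one step from two commercial compounds.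

## Alternatives that were turned down

**Alternative 1:** The textbook route cuts only ring A, back to the 4,4-disubstituted cyclohexanone A1 and a three-carbon C–C–C–N annulation partner. The forward key step is condensation, cyclisation and aromatisation of the ketone with that unit. It was turned down because A1 is achiral: its two α-methylene groups are enantiotopic and the annulation chooses between them without control, so the quaternary centre comes out racemic. An enantioselective version has to pass through the chiral enone A2. That requires a separate asymmetric synthesis of the quaternary centre, site-selective annulation at the saturated α-carbon, and a hydrogenation. The key step would then build ring A only and set nothing.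

**Alternative 2:** The bicycle is bought as ketone A3, and the C6–aryl and C6–CH2 bonds are disconnected. The forward key steps are α-arylation to A4 and a palladium-catalysed asymmetric allylic alkylation of its enolate to A5. It was turned down for three reasons:
- The key step makes one C–C bond on a purchased ring system.
- The C5 carbonyl, needed only to activate C6, must then be removed from a neopentylic position between the quaternary carbon and the pyridine. Hydrazone formation there is hindered, and any cationic deoxygenation invites a 1,2-shift of the electron-rich aryl group from C6 to C5.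
- The allyl group must be cut down to the aminoethyl chain by oxidative cleavage in the presence of the electron-rich arene and the pyridine nitrogen.

The step count is no lower, and the risk sits in three places instead of one.

**Alternative 3:** One aromatic ring is made from another. Ring A is cut at C8a–C4a and C4–C3 back to the 1,2,4-triazine A6, which carries a tethered terminal alkyne. The forward key step is an intramolecular inverse-electron-demand Diels–Alder reaction with loss of dinitrogen, giving the target directly. This closes both rings thermally and without metal. It was turned down because A6 has four different arms on the quaternary carbon, so the stereocentre must come from an independent asymmetric synthesis of an acyclic quaternary centre; the cycloaddition contributes nothing to the stereochemical problem. The triazine must also be built from a nitrile through an amidrazone and a 1,2-dicarbonyl condensation, whereas the chosen key step uses the nitrile itself.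

Key step: step 4

Assumption: the SMILES is read as R at C6; compounds 11 to 13 have the same spatial arrangement but are named S, because C5 outranks the chain until the chain carbon β to C6 bears nitrogen.
Assumption: the sense of induction of the chiral cobalt catalyst in step 4 cannot be derived a priori; the ligand antipode that gives (S)-12 is used (both antipodes are commercial).

## Route

Step 1
Reactants: 1 2-(3,4-dimethoxyphenyl)acetaldehyde; 2 acrylonitrile
Product: 4 4-(3,4-dimethoxyphenyl)-4-formylheptanedinitrile, via mono-adduct 3 (not isolated)
Conditions: 2 (2.5 equiv), benzyltrimethylammonium hydroxide (10 mol %), t-BuOH, 0 °C to rt, slow addition of 1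
Reagents that add atoms: acrylonitrile 2, C=CC#N
Why: Base-catalysed double Michael addition (cyanoethylation) at the doubly activated benzylic α-carbon of the arylacetaldehyde; after the second addition the aldehyde is no longer enolisable, which ends the sequence at the quaternary stage. Slow addition of 1 into excess acceptor keeps self-aldol condensation down.

Step 2
Reactants: 4 4-(3,4-dimethoxyphenyl)-4-formylheptanedinitrile; 5 (methoxymethyl)triphenylphosphonium chloride
Product: 7 4-(3,4-dimethoxyphenyl)-4-(2-oxoethyl)heptanedinitrile, via enol ether 6 (not isolated)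
Conditions: 5 (1.5 equiv), KOtBu (1.4 equiv), THF, 0 °C; then 4, 0 °C to rt; then 1 M aq. HCl, rt
Reagents that add atoms: (methoxymethyl)triphenylphosphonium chloride 5, COC[P+](c1ccccc1)(c1ccccc1)c1ccccc1.[Cl-]; water, O
Why: Wittig reaction of the non-enolisable neopentylic aldehyde with the methoxymethylene ylide, then mild acid hydrolysis of the enol ether, gives the one-carbon homologated aldehyde. The ylide is preformed with the base as the limiting component so that no free alkoxide meets the dinitrile.

Step 3
Reactants: 7 4-(3,4-dimethoxyphenyl)-4-(2-oxoethyl)heptanedinitrile; 8 dimethyl (1-diazo-2-oxopropyl)phosphonate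
Product: 9 4-(3,4-dimethoxyphenyl)-4-(prop-2-yn-1-yl)heptanedinitrile
Conditions: 8 (1.3 equiv), K2CO3 (2 equiv), MeOH, 0 °C to rt
Reagents that add atoms: dimethyl (1-diazo-2-oxopropyl)phosphonate 8, COP(=O)(OC)C(=[N+]=[N-])C(C)=O
Why: Seyferth–Gilbert homologation in the Ohira–Bestmann variant converts the aldehyde into the terminal alkyne under mild carbonate/methanol conditions that leave the nitriles alone. The product 9 is achiral, so enolisation of 7 costs nothing.

Step 4
Reactants: 9 4-(3,4-dimethoxyphenyl)-4-(prop-2-yn-1-yl)heptanedinitrile; 10 ethynyltrimethylsilane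
Product: 12 3-[(6S)-6-(3,4-dimethoxyphenyl)-5,6,7,8-tetrahydroquinolin-6-yl]propanenitrile, via 2-silylpyridine 11 (not isolated)
Conditions: CoBr2 (10 mol %), enantiopure Ph-BPE (12 mol %), Zn (20 mol %), ZnI2 (20 mol %), 10 (3 equiv), THF, 40 °C, slow addition of 9; then K2CO3 (cat.), MeOH, 40 °C
Reagents that add atoms: ethynyltrimethylsilane 10, C[Si](C)(C)C#C
Why: Proposed new method: a low-valent cobalt–bisphosphine complex (from CoBr2, the ligand and Zn) should couple the terminal alkyne of 9 with 10 to a cobaltacyclopentadiene with the tether and the silyl group next to cobalt, after which one of the two enantiotopic 2-cyanoethyl arms inserts its C≡N into the Co–C4a bond and C2–N1 reductive elimination releases 11. The closest known reaction types are the cobalt-catalysed cocyclisation of ω-alkynyl nitriles with silylalkynes to 5,6,7,8-tetrahydroquinolines and the enantioselective desymmetrising [2+2+2] cycloaddition of alkyne-tethered malononitriles; new here is a prochiral carbon two atoms away from each nitrile. Ring A is closed by the metal-templated [2+2+2] union (bonds C8a–C4a, C4–C3, C2–N1), and ring B by intramolecular delivery of the nitrile through the four-atom tether C5–C6–C7–C8, which forms a six-membered ring onto C4a. C6 becomes stereogenic when one arm is consumed; the control element is the C2-symmetric bis(phospholane) on cobalt, which must tell the aryl group from the spectator cyanoethyl arm in the half-chair of the forming ring B, where the bulky aryl group should take the pseudo-equatorial position. The step needs chemoselectivity for the nitrile over a second alkyne, which the tether, the geminal disubstitution at C6 (Thorpe–Ingold effect) and the silyl group of 10 should provide. It also needs enantiotopos selectivity, which only the catalyst can provide. The silyl regiochemistry does not affect the skeleton, and the expected 2-silyl group of 11 is removed by base-catalysed methanolysis, to which 2-pyridylsilanes are labile. The enantiomeric purity of 12 is to be assayed on a chiral stationary phase.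

Step 5
Reactants: 12 3-[(6S)-6-(3,4-dimethoxyphenyl)-5,6,7,8-tetrahydroquinolin-6-yl]propanenitrile
Product: 13 3-[(6S)-6-(3,4-dimethoxyphenyl)-5,6,7,8-tetrahydroquinolin-6-yl]propanamide
Conditions: PtH(PMe2OH)(PMe2O)2H (2 mol %), EtOH/H2O 4:1, 80 °C
Reagents that add atoms: water, O
Why: Platinum-catalysed hydration of a nitrile under neutral conditions stops at the primary amide and tolerates pyridines; no oxidant is present, so the pyridine nitrogen and the aryl ring are safe.

Step 6
Reactants: 13 3-[(6S)-6-(3,4-dimethoxyphenyl)-5,6,7,8-tetrahydroquinolin-6-yl]propanamide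
Product: 15 methyl N-{2-[(6R)-6-(3,4-dimethoxyphenyl)-5,6,7,8-tetrahydroquinolin-6-yl]ethyl}carbamate, via isocyanate 14 (not isolated)
Conditions: PhI(OAc)2 (1.1 equiv), KOH (2.5 equiv), MeOH, 0 °C to rt
Reagents that add atoms: methanol, CO
Why: Hofmann rearrangement with a trivalent iodine reagent; the primary CH2 migrates from carbon to nitrogen and the isocyanate is trapped by the solvent as the methyl carbamate. C6 is two bonds from the migrating carbon and is not affected; the descriptor changes to R only because the chain now outranks C5.

Step 7
Reactants: 15 methyl N-{2-[(6R)-6-(3,4-dimethoxyphenyl)-5,6,7,8-tetrahydroquinolin-6-yl]ethyl}carbamate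
Product: 16 2-[(6R)-6-(3,4-dimethoxyphenyl)-5,6,7,8-tetrahydroquinolin-6-yl]-N-methylethan-1-amine
Conditions: LiAlH4 (3 equiv), THF, reflux; aq. NaOH work-up
Reagents that add atoms: none
Why: LiAlH4 reduction of a carbamate to the N-methylamine: methoxide is expelled and the carbamate carbonyl carbon becomes the N-methyl group. Aryl ethers and the alkylpyridine are inert to the hydride under these conditions.

Step 8
Reactants: 16 2-[(6R)-6-(3,4-dimethoxyphenyl)-5,6,7,8-tetrahydroquinolin-6-yl]-N-methylethan-1-amine
Product: 17 N-{2-[(6R)-6-(3,4-dimethoxyphenyl)-5,6,7,8-tetrahydroquinolin-6-yl]ethyl}-N-methylacetamide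
Conditions: Ac2O (1.5 equiv), Et3N (2 equiv), CH2Cl2, 0 °C to rt
Reagents that add atoms: acetic anhydride, CC(=O)OC(C)=O
Why: N-acylation of the secondary amine; the pyridine nitrogen is acylated only reversibly and returns on aqueous work-up.

## Compound list

1 | 2-(3,4-dimethoxyphenyl)acetaldehyde | COc1ccc(CC=O)cc1OC | starting material
2 | acrylonitrile | C=CC#N | starting material
3 | 4-(3,4-dimethoxyphenyl)-5-oxopentanenitrile (racemic mono-adduct) | COc1ccc(C(CCC#N)C=O)cc1OC | intermediate
4 | 4-(3,4-dimethoxyphenyl)-4-formylheptanedinitrile | COc1ccc(C(CCC#N)(CCC#N)C=O)cc1OC | intermediate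
5 | (methoxymethyl)triphenylphosphonium chloride | COC[P+](c1ccccc1)(c1ccccc1)c1ccccc1.[Cl-] | starting material
6 | 4-(3,4-dimethoxyphenyl)-4-(2-methoxyethenyl)heptanedinitrile (E/Z mixture) | COC=CC(CCC#N)(CCC#N)c1ccc(OC)c(OC)c1 | intermediate
7 | 4-(3,4-dimethoxyphenyl)-4-(2-oxoethyl)heptanedinitrile | COc1ccc(C(CCC#N)(CCC#N)CC=O)cc1OC | intermediate
8 | dimethyl (1-diazo-2-oxopropyl)phosphonate | COP(=O)(OC)C(=[N+]=[N-])C(C)=O | starting material
9 | 4-(3,4-dimethoxyphenyl)-4-(prop-2-yn-1-yl)heptanedinitrile | COc1ccc(C(CCC#N)(CCC#N)CC#C)cc1OC | intermediate
10 | ethynyltrimethylsilane | C[Si](C)(C)C#C | starting material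
11 | 3-[(6S)-6-(3,4-dimethoxyphenyl)-2-(trimethylsilyl)-5,6,7,8-tetrahydroquinolin-6-yl]propanenitrile | COc1ccc([C@]2(CCC#N)CCc3nc([Si](C)(C)C)ccc3C2)cc1OC | intermediate
12 | 3-[(6S)-6-(3,4-dimethoxyphenyl)-5,6,7,8-tetrahydroquinolin-6-yl]propanenitrile | COc1ccc([C@]2(CCC#N)CCc3ncccc3C2)cc1OC | intermediate
13 | 3-[(6S)-6-(3,4-dimethoxyphenyl)-5,6,7,8-tetrahydroquinolin-6-yl]propanamide | COc1ccc([C@]2(CCC(N)=O)CCc3ncccc3C2)cc1OC | intermediate
14 | (6R)-6-(3,4-dimethoxyphenyl)-6-(2-isocyanatoethyl)-5,6,7,8-tetrahydroquinoline | COc1ccc([C@]2(CCN=C=O)CCc3ncccc3C2)cc1OC | intermediate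
15 | methyl N-{2-[(6R)-6-(3,4-dimethoxyphenyl)-5,6,7,8-tetrahydroquinolin-6-yl]ethyl}carbamate | COc1ccc([C@]2(CCNC(=O)OC)CCc3ncccc3C2)cc1OC | intermediate
16 | 2-[(6R)-6-(3,4-dimethoxyphenyl)-5,6,7,8-tetrahydroquinolin-6-yl]-N-methylethan-1-amine | COc1ccc([C@]2(CCNC)CCc3ncccc3C2)cc1OC | intermediate
17 | N-{2-[(6R)-6-(3,4-dimethoxyphenyl)-5,6,7,8-tetrahydroquinolin-6-yl]ethyl}-N-methylacetamide | COc1ccc([C@]2(CCN(C)C(C)=O)CCc3ncccc3C2)cc1OC | target

## Step count and least certain steps

Total step count: 8. Longest linear sequence: 8 steps (from 1).

**Step 4 (key step, proposed new method).** Three things may go wrong. The catalyst may discriminate poorly between the two enantiotopic cyanoethyl arms, because the prochiral carbon is remote from the metal. A second alkyne may enter the cobaltacycle in place of the tethered nitrile (benzannulation), or the terminal alkyne may oligomerise. The silyl group may end up at C3, where methanolysis is slow and fluoride would be needed.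

Fallback with known chemistry, setting out from 9 (with 10) and returning at 12: the established achiral cocyclisation of an ω-alkynyl nitrile with a silylalkyne is run with CpCo(CO)2 (cyclopentadienylcobalt dicarbonyl) in refluxing xylene under irradiation. This gives racemic 3-[6-(3,4-dimethoxyphenyl)-2-(trimethylsilyl)-5,6,7,8-tetrahydroquinolin-6-yl]propanenitrile F1. Methanolysis with K2CO3 in MeOH gives racemic 3-[6-(3,4-dimethoxyphenyl)-5,6,7,8-tetrahydroquinolin-6-yl]propanenitrile F2. Preparative chromatography on a polysaccharide chiral stationary phase then separates 12 from 3-[(6R)-6-(3,4-dimethoxyphenyl)-5,6,7,8-tetrahydroquinolin-6-yl]propanenitrile F3, which is discarded. Stereocontrol thus moves from catalytic desymmetrisation to resolution, at the cost of half the material.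

**Step 1.** The enolisable arylacetaldehyde may undergo self-aldol condensation, the acrylonitrile may polymerise anionically, or the reaction may stall at mono-adduct 3.

Fallback, setting out from 2 and returning at 4: methyl 2-(3,4-dimethoxyphenyl)acetate F4, which does not self-condense, is doubly cyanoethylated with 2 (cat. KOtBu, t-BuOH) to methyl 4-cyano-2-(2-cyanoethyl)-2-(3,4-dimethoxyphenyl)butanoate F5. Chemoselective ester reduction with LiBH4 (THF/MeOH) gives 4-(3,4-dimethoxyphenyl)-4-(hydroxymethyl)heptanedinitrile F6, and Dess–Martin oxidation gives 4.

**Step 2.** Any free alkoxide may trigger a Thorpe–Ziegler cyclisation between the two cyanoethyl arms. During enol ether hydrolysis, acid may promote Friedel–Crafts closure of the new aldehyde onto the electron-rich aryl ring.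

Fallback, setting out from 4 and returning at 7, avoiding both strong base and acid: non-basic titanium–zinc methylenation (Zn, CH2Br2, TiCl4, THF/CH2Cl2) gives 4-(3,4-dimethoxyphenyl)-4-ethenylheptanedinitrile F7. Anti-Markovnikov hydroboration with 9-BBN and oxidation with NaBO3 gives 4-(3,4-dimethoxyphenyl)-4-(2-hydroxyethyl)heptanedinitrile F8, and Dess–Martin oxidation gives 7.

**Step 6.** The trivalent iodine reagent may oxidise the dimethoxyphenyl ring or the pyridine nitrogen, or isocyanate 14 may be captured by unreacted amide to give an acylurea.

Fallback, setting out from 12 and returning at 15, without an oxidant: nitrile 12 is hydrolysed (KOH, aqueous ethylene glycol, 120 °C) to 3-[(6S)-6-(3,4-dimethoxyphenyl)-5,6,7,8-tetrahydroquinolin-6-yl]propanoic acid F9. A Curtius rearrangement with diphenylphosphoryl azide and Et3N in toluene at 80 °C proceeds through 3-[(6S)-6-(3,4-dimethoxyphenyl)-5,6,7,8-tetrahydroquinolin-6-yl]propanoyl azide F10 to isocyanate 14, which is trapped with MeOH to give 15.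

## Further compounds

F1 | step 4 | 3-[6-(3,4-dimethoxyphenyl)-2-(trimethylsilyl)-5,6,7,8-tetrahydroquinolin-6-yl]propanenitrile (racemic) | COc1ccc(C2(CCC#N)CCc3nc([Si](C)(C)C)ccc3C2)cc1OC
F2 | step 4 | 3-[6-(3,4-dimethoxyphenyl)-5,6,7,8-tetrahydroquinolin-6-yl]propanenitrile (racemic) | COc1ccc(C2(CCC#N)CCc3ncccc3C2)cc1OC
F3 | step 4 | 3-[(6R)-6-(3,4-dimethoxyphenyl)-5,6,7,8-tetrahydroquinolin-6-yl]propanenitrile | COc1ccc([C@@]2(CCC#N)CCc3ncccc3C2)cc1OC
F4 | step 1 | methyl 2-(3,4-dimethoxyphenyl)acetate | COC(=O)Cc1ccc(OC)c(OC)c1
F5 | step 1 | methyl 4-cyano-2-(2-cyanoethyl)-2-(3,4-dimethoxyphenyl)butanoate | COC(=O)C(CCC#N)(CCC#N)c1ccc(OC)c(OC)c1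
F6 | step 1 | 4-(3,4-dimethoxyphenyl)-4-(hydroxymethyl)heptanedinitrile | COc1ccc(C(CO)(CCC#N)CCC#N)cc1OC
F7 | step 2 | 4-(3,4-dimethoxyphenyl)-4-ethenylheptanedinitrile | COc1ccc(C(C=C)(CCC#N)CCC#N)cc1OC
F8 | step 2 | 4-(3,4-dimethoxyphenyl)-4-(2-hydroxyethyl)heptanedinitrile | COc1ccc(C(CCO)(CCC#N)CCC#N)cc1OC
F9 | step 6 | 3-[(6S)-6-(3,4-dimethoxyphenyl)-5,6,7,8-tetrahydroquinolin-6-yl]propanoic acid | COc1ccc([C@]2(CCC(=O)O)CCc3ncccc3C2)cc1OC
F10 | step 6 | 3-[(6S)-6-(3,4-dimethoxyphenyl)-5,6,7,8-tetrahydroquinolin-6-yl]propanoyl azide | COc1ccc([C@]2(CCC(=O)N=[N+]=[N-])CCc3ncccc3C2)cc1OC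
A1 | alternative 1 | N-{2-[1-(3,4-dimethoxyphenyl)-4-oxocyclohexyl]ethyl}-N-methylacetamide | COc1ccc(C2(CCN(C)C(C)=O)CCC(=O)CC2)cc1OC
A2 | alternative 1 | N-{2-[(1R)-1-(3,4-dimethoxyphenyl)-4-oxocyclohex-2-en-1-yl]ethyl}-N-methylacetamide | COc1ccc([C@]2(CCN(C)C(C)=O)C=CC(=O)CC2)cc1OC
A3 | alternative 2 | 7,8-dihydroquinolin-5(6H)-one | O=C1CCCc2ncccc12
A4 | alternative 2 | 6-(3,4-dimethoxyphenyl)-7,8-dihydroquinolin-5(6H)-one (racemic) | COc1ccc(C2CCc3ncccc3C2=O)cc1OC
A5 | alternative 2 | (6R)-6-(3,4-dimethoxyphenyl)-6-(prop-2-en-1-yl)-7,8-dihydroquinolin-5(6H)-one | COc1ccc([C@]2(CC=C)CCc3ncccc3C2=O)cc1OC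
A6 | alternative 3 | N-{(3R)-3-(3,4-dimethoxyphenyl)-3-[2-(1,2,4-triazin-3-yl)ethyl]hex-5-yn-1-yl}-N-methylacetamide | COc1ccc([C@](CC#C)(CCN(C)C(C)=O)CCc2nccnn2)cc1OC
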